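**Early ratio.** Begin at the earliest readings. At 1.33 h the ratio [isomer of the product]/[target] reads 0.276 in the green run and 0.212 in the red run. Those values lie on either side of the values at 20.0 h.

all flasks: starting material 0.20 M

|  | reagent | remark | time |
|---|---|---|---|
| green | 2.5 equiv | run made earlier |  |
| red | 4 equiv | run made earlier |  |
| flask | 1.80 equiv |  | 30 h |

| run | time / h | isomer of the product / % | target / % |
|---|---|---|---|
| green | 1.33 | 7.2 | 26.1 |
| green | 3.00 | 10.6 | 46.0 |
| green | 8.00 | 17.4 | 70.7 |
| green | 20.0 | 19.0 | 79.8 |
| red | 1.33 | 7.0 | 33.0 |
| red | 3.00 | 12.0 | 53.0 |
| red | 8.00 | 17.1 | 75.6 |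
| red | 20.0 | 19.1 | 80.7 |

(readings scatter by 0.5 percentage points)

* ratio of isomer of the product to target at 8.0 min
* ratio of isomer of the product to target at 30 h

- steps that have been proposed: target <-> isomer of the product; intermediate D -> target; reagent + intermediate A <-> intermediate C; starting material <-> dormant form; intermediate B -> intermediate D; starting material + reagent -> intermediate A; reagent + intermediate A -> intermediate B

**Resting ratio.** Average the two readings at 20.0 h to get the resting ratio 0.237, the read equilibrium constant of the pair, at which target and isomer of the product go on exchanging with no net change. Integrate the exchange under a steady feed: the ratio falls short of this value by about the relaxation time over the elapsed time. The earliest readings stand at 1.33 h, ten times the time 8.0 min, and show no clear shortfall, so they bound the ratio at 8.0 min only loosely. Take the resting ratio as a ceiling at 8.0 min, and commit to it as the value at 30 h.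

**Reagent ledger.** In this flask, reagent is the limiting reagent. Enter one equivalent for each starting material that becomes intermediate A, and a second for each intermediate A that goes on to product. The green and red runs show 98.8% and 99.8% as product at 20.0 h, but this flask holds 1.80 equiv. Close the books with all starting material converted: 0.800 per mole reaches product and 0.200 stays at intermediate A. Split the product by the resting ratio, which leaves target at 64.7%.

**The check.** The forecast gave 0.12 (range 0.04 to 0.24), "about 0.12, poorly determined", and 0.237 (range 0.222 to 0.252). The flask gives 0.225 at 8.0 min and 0.240 at 30 h, with target at 65.0%.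

    target ⇌ isomer of the product (K = 0.240, k = 0.860 min⁻¹)
    intermediate D → target (k = 0.870 min⁻¹)
    reagent + intermediate A ⇌ intermediate C (K = 16.0 L mol⁻¹, k = 0.730 L mol⁻¹ min⁻¹)
    starting material ⇌ dormant form (K = 0.580, k = 0.0260 min⁻¹)
    intermediate B → intermediate D (k = 0.600 min⁻¹)
    starting material + reagent → intermediate A (k = 0.260 L mol⁻¹ min⁻¹)
    reagent + intermediate A → intermediate B (k = 0.120 L mol⁻¹ min⁻¹)

**Early balance.** Remove the back reaction of isomer of the product to target from the simulated run, and the ratio at 8.0 min climbs from 0.225 to 3.11. So the back reaction holds the ratio down so early. The pair relaxes in 0.225 min, far shorter than 8.0 min.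

**Second flask.** Take the neighbour charged with 0.450 equiv of reagent. The resting ratio gives 0.237, and so isomer of the product at 1.07% beside target at 4.52%. The computed ratio there is 0.223 at 8.0 min and 0.240 at 30 h, with isomer of the product at 1.09%.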